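**Retrosynthetic overview**
- The target is the symmetrical disulfide of two identical 2-amino-4-(4-methoxyphenyl)-1-methylimidazole halves. Both C5–S bonds are cut back to the C5–H imidazole, with disulfur dichloride as the S–S linchpin in the last step.
- The strategy rests on creatinine. Its N1(Me), C2(NH2), N3, C4 and C5 are the imidazole ring atoms, already assembled with the right N-methyl regiochemistry. The C4 carbonyl marks the aryl-bearing carbon and the C5 methylene marks the sulfur-bearing carbon.
- The C4–aryl bond is cut by a Suzuki–Miyaura disconnection to 4-methoxyphenylboronic acid and a 4-triflyloxyimidazole. The triflate comes from N,N-di-Boc protection and aromatizing O-triflation of creatinine.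
- No ring is built. The imidazole ring is bought with creatinine and aromatized in the triflation, and the anisyl ring arrives with the boronic acid.

Key step: step 3

Remark: the target has no stereocentre and the helicity about the S–S bond is not configurationally stable, so the compound is achiral in practice and no enantiocontrol is needed.

**Step 1**
Reactants: 1 creatinine; 2 di-tert-butyl dicarbonate
Product: 4 di-tert-butyl N-(1-methyl-4-oxo-4,5-dihydro-1H-imidazol-2-yl)imidodicarbonate, via tert-butyl N-(1-methyl-4-oxo-4,5-dihydro-1H-imidazol-2-yl)carbamate 3 (not isolated)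
Conditions: Boc2O (2.2 equiv), DMAP (0.2 equiv), Et3N (1 equiv), DMF, 0 °C → rt
Reagents that add atoms: di-tert-butyl dicarbonate (2), CC(C)(C)OC(=O)OC(=O)OC(C)(C)C
Why: In this DMAP-catalysed N-tert-butoxycarbonylation the first Boc group acidifies the remaining N–H, which is then acylated to the exocyclic imidodicarbonate as with the amino groups of cytosine, guanine and 2-aminoazoles, while limiting Boc2O to 2.2 equiv should keep the C5 enol from being carbonated.

**Step 2**
Reactants: 4 di-tert-butyl N-(1-methyl-4-oxo-4,5-dihydro-1H-imidazol-2-yl)imidodicarbonate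
Product: 6 di-tert-butyl N-[1-methyl-4-(trifluoromethylsulfonyloxy)-1H-imidazol-2-yl]imidodicarbonate, via potassium 2-[bis(tert-butoxycarbonyl)amino]-1-methyl-1H-imidazol-4-olate 5 (not isolated)
Conditions: KHMDS (1.1 equiv), THF, −78 °C; then PhNTf2 (1.1 equiv), −78 → 0 °C; Et3N-deactivated silica
Reagents that add atoms: N-phenylbis(trifluoromethanesulfonimide), O=S(=O)(N(c1ccccc1)S(=O)(=O)C(F)(F)F)C(F)(F)F
Why: This is the enol triflation of an azolone (as in oxazol-4(5H)-one → oxazol-4-yl triflate), in which KHMDS removes a C5 proton flanked by N1 and the C4 carbonyl to give an aromatic imidazol-4-olate that PhNTf2 should sulfonylate on oxygen, because only O-attack keeps the 6π imidazole and no N–H is left to compete.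

**Step 3**
Reactants: 6 di-tert-butyl N-[1-methyl-4-(trifluoromethylsulfonyloxy)-1H-imidazol-2-yl]imidodicarbonate; 7 4-methoxyphenylboronic acid
Product: 8 di-tert-butyl N-[4-(4-methoxyphenyl)-1-methyl-1H-imidazol-2-yl]imidodicarbonate
Conditions: 7 (1.3 equiv), XPhos Pd G3 (3 mol %), K3PO4 (0.5 M aq, 2 equiv), THF, 40 °C, degassed
Reagents that add atoms: 4-methoxyphenylboronic acid (7), COc1ccc(B(O)O)cc1
Why: Monoligated XPhos–Pd(0) inserts into the C4–O bond of 6, which lies α to the pyridine-type N3 and is made less electron-rich by the N(Boc)2 group; the phosphate-activated boronate of 7 then transmetalates and reductive elimination forms the C4–C(aryl) bond. The closest known reaction type is the Suzuki–Miyaura coupling of lactam-derived heteroaryl enol triflates such as oxazol-4-yl and thiazol-4-yl triflates. No ring is closed and no stereocentre is formed, and this one skeletal bond completes the carbon–nitrogen skeleton of one half of the target. The step needs C–O oxidative addition to outrun S–O hydrolysis of the triflate and cleavage of the imidodicarbonate, which a fast bulky-phosphine catalyst at 40 °C with a mild phosphate base should secure. Site selectivity is inherent, since 6 has a single C–X bond and its C5–H is inert under these conditions. Full protection of the exocyclic nitrogen leaves no guanidine-type N–H to bind palladium.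

**Step 4**
Reactants: 8 di-tert-butyl N-[4-(4-methoxyphenyl)-1-methyl-1H-imidazol-2-yl]imidodicarbonate
Product: 10 4-(4-methoxyphenyl)-1-methyl-1H-imidazol-2-amine, via 4-(4-methoxyphenyl)-1-methyl-1H-imidazol-2-amine hydrochloride 9 (not isolated)
Conditions: 4 M HCl in dioxane, rt; concentrate; then 1 M aq NaOH, EtOAc extraction; used promptly under N2
Reagents that add atoms: none
Why: Acidolysis of both tert-butyl carbamates (loss of isobutene, then decarboxylation) leaves the aryl methyl ether and the imidazole untouched, and protonation of the product as its imidazolium salt should shield C5 from tert-butylation.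

**Step 5**
Reactants: 10 4-(4-methoxyphenyl)-1-methyl-1H-imidazol-2-amine (two molecules)
Product: 12 5,5'-disulfanediylbis[4-(4-methoxyphenyl)-1-methyl-1H-imidazol-2-amine], via its dihydrochloride 11 (not isolated)
Conditions: S2Cl2 (0.5 equiv, slow addition), AcOH, rt; concentrate; then sat. aq NaHCO3
Reagents that add atoms: disulfur dichloride, ClSSCl
Why: In this electrophilic heteroaromatic sulfenylation with S2Cl2, a known way to symmetrical diheteroaryl disulfides, C5 is the enamine-type terminus activated by N1 and the 2-amino group and the only free ring position, so each S–Cl end of half an equivalent of S2Cl2 should be taken up by one molecule of 10 while acetic acid tempers the amino group against N-sulfenylation.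

**Compound list**
1 | creatinine (2-amino-1-methyl-1,5-dihydro-4H-imidazol-4-one) | CN1CC(=O)N=C1N | starting material
2 | di-tert-butyl dicarbonate | CC(C)(C)OC(=O)OC(=O)OC(C)(C)C | starting material
3 | tert-butyl N-(1-methyl-4-oxo-4,5-dihydro-1H-imidazol-2-yl)carbamate | CN1CC(=O)N=C1NC(=O)OC(C)(C)C | intermediate
4 | di-tert-butyl N-(1-methyl-4-oxo-4,5-dihydro-1H-imidazol-2-yl)imidodicarbonate | CN1CC(=O)N=C1N(C(=O)OC(C)(C)C)C(=O)OC(C)(C)C | intermediate
5 | potassium 2-[bis(tert-butoxycarbonyl)amino]-1-methyl-1H-imidazol-4-olate | Cn1cc([O-])nc1N(C(=O)OC(C)(C)C)C(=O)OC(C)(C)C.[K+] | intermediate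
6 | di-tert-butyl N-[1-methyl-4-(trifluoromethylsulfonyloxy)-1H-imidazol-2-yl]imidodicarbonate | Cn1cc(OS(=O)(=O)C(F)(F)F)nc1N(C(=O)OC(C)(C)C)C(=O)OC(C)(C)C | intermediate
7 | 4-methoxyphenylboronic acid | COc1ccc(B(O)O)cc1 | starting material
8 | di-tert-butyl N-[4-(4-methoxyphenyl)-1-methyl-1H-imidazol-2-yl]imidodicarbonate | COc1ccc(-c2cn(C)c(N(C(=O)OC(C)(C)C)C(=O)OC(C)(C)C)n2)cc1 | intermediate
9 | 4-(4-methoxyphenyl)-1-methyl-1H-imidazol-2-amine hydrochloride | COc1ccc(-c2cn(C)c(N)n2)cc1.Cl | intermediate
10 | 4-(4-methoxyphenyl)-1-methyl-1H-imidazol-2-amine | COc1ccc(-c2cn(C)c(N)n2)cc1 | intermediate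
11 | 5,5'-disulfanediylbis[4-(4-methoxyphenyl)-1-methyl-1H-imidazol-2-amine] dihydrochloride | COc1ccc(-c2nc(N)n(C)c2SSc2c(-c3ccc(OC)cc3)nc(N)n2C)cc1.Cl.Cl | intermediate
12 | 5,5'-disulfanediylbis[4-(4-methoxyphenyl)-1-methyl-1H-imidazol-2-amine] (achiral) | COc1ccc(-c2nc(N)n(C)c2SSc2c(-c3ccc(OC)cc3)nc(N)n2C)cc1 | target

Total step count: 5. Longest linear sequence: 5 steps (1 → 4 → 6 → 8 → 10 → 12).

**Steps most likely to fail**

1. **Step 3 (key coupling).** Oxidative addition into the fairly electron-rich azolyl C–O bond may be slower than hydrolytic S–O cleavage of the triflate by the aqueous base. It may also be slower than protodeboronation of the boronic acid. The fallback sets out from 6 and replaces the base-mediated boron transmetalation with an anhydrous, base-free Negishi coupling. Commercial 4-methoxyphenylmagnesium bromide is transmetalated with ZnCl2 in THF to 4-methoxyphenylzinc chloride F1. This reagent is coupled with 6 under Pd-PEPPSI-IPr catalysis in THF at rt to 50 °C. The fallback comes back to the route at 8.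

2. **Step 2 (triflation).** The ambident enolate may be sulfonylated at C5 or N3 instead of oxygen, and the triflate may hydrolyse during work-up or on silica. The fallback sets out from 4 and activates the carbonyl oxygen as a phosphate instead of a sulfonate. KHMDS in THF at −78 °C followed by the hard electrophile diphenyl chlorophosphate should give the chromatography-stable 2-[bis(tert-butoxycarbonyl)amino]-1-methyl-1H-imidazol-4-yl diphenyl phosphate F2. F2 is coupled with 7 in the manner of lactam-derived ketene aminal phosphates (Pd(PPh3)4, K3PO4, dioxane, 80 °C). The fallback comes back to the route at 8.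

3. **Step 1 (exhaustive Boc protection).** The second acylation may go to ring N3 or to the enol oxygen instead of the exocyclic nitrogen, and the poor solubility of creatinine may stall the reaction. The fallback sets out from 3, isolated this time by using 1.1 equiv of Boc2O without DMAP, and moves the second protection to after aromatization. KHMDS (2.1 equiv, THF, −78 °C) forms the N,O-dianion. One equivalent of PhNTf2 should triflate its more reactive oxyanion to give tert-butyl N-[1-methyl-4-(trifluoromethylsulfonyloxy)-1H-imidazol-2-yl]carbamate F3. In F3 the carbamate N–H is the only acylable site, so Boc2O (2) with DMAP in CH2Cl2 places the second Boc group unambiguously. The fallback comes back to the route at 6.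

**Further compounds**
F1 | step 3 | 4-methoxyphenylzinc chloride | COc1ccc([Zn]Cl)cc1
F2 | step 2 | 2-[bis(tert-butoxycarbonyl)amino]-1-methyl-1H-imidazol-4-yl diphenyl phosphate | Cn1cc(OP(=O)(Oc2ccccc2)Oc2ccccc2)nc1N(C(=O)OC(C)(C)C)C(=O)OC(C)(C)C
F3 | step 1 | tert-butyl N-[1-methyl-4-(trifluoromethylsulfonyloxy)-1H-imidazol-2-yl]carbamate | Cn1cc(OS(=O)(=O)C(F)(F)F)nc1NC(=O)OC(C)(C)C
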